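Whatever happens in this flask, Q, L and E together make up the whole charge: D is charged at 0.0066 mol% of the Q, less than the scatter of a reading, so what D holds bound cannot show. E, which nobody read, is then the fraction of the charge gone from Q, minus L.

| flask | Q | D | remark | time |
|---|---|---|---|---|
| east | 46 mM | 0.0066 mol% | the very flask that is asked about, followed so far |  |
| south | 46 mM | 0.013 mol% | run made earlier |  |
| flask | 46 mM | 0.0066 mol% |  | 15 min |

- east (time / min: L / %, Q / %): 1.00: 4.7, 91.7; 3.00: 8.7, 84.2; 6.00: 11.6, 76.0; 10.0: 11.5, 71.8
- south (time / min: L / %, Q / %): 2.00: 12.9, 81.3; 4.00: 15.2, 71.9; 6.00: 13.1, 66.7; 8.00: 15.3, 63.5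

(readings scatter by 1 percentage point)

- percent here means Q units held: one Z counts as two
- removed L is counted in
- steps under discussion: 2 X -> Z; Q + D <-> X; X <-> D + L; L <-> E
- additions bring no volume worth counting

- eta: at 15 min add D, 100% of the amount charged, then wait 30 min
- zeta: at 15 min take out 90% of the L then present, then wait 30 min
- gamma: change nothing and wait 30 min more
- delta: at 15 min add Q, 50.0% of the amount charged, then wait 30 min

- L, in percent of the Q first charged, at 15 min
- what to do for the largest gain in L; "none" if nothing gains more than 2 percentage points (eta / zeta / gamma / delta / none)
- L present, with what was taken out counted in, in percent of the Q first charged, after gamma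
- L present, with what was taken out counted in, in percent of the Q first charged, after delta

Two chemists dispute L in the east flask at 15 min. They agree on the fraction gone from Q. The runs lie roughly on one curve against loading times time, and the east flask at 15 min has 0.952 of the product of the south run at its last reading, so about 36.5% of the charge has left Q.

They part on how that fraction divides. The first takes the even split as the zero of the scale: nothing yet tells L from E, and the east reading at 6.00 min gives L a share of 0.483. That makes L 18.2%.

The second pools the last reading of each run and gets 0.414 as the share of L, L divided by the fraction gone from Q, the selectivity between L and E. This is a reading and carries the scatter. It makes L 15.1%, and the gap of 3.1 percentage points between the two chemists exceeds the scatter.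

The forecast, on the second side and a little below that chemist's figure, gives 14.3% now, eta as best, 20% after gamma and 22.5% after delta, holding that “L and E equilibrate quickly”.

The flask gives 14.1%, with eta best at a gain of 16 points against 13 points for zeta, then 19.0% after gamma and 19.1% after delta. The even split loses, but it has its region early on: the share of L in the flask falls from 0.767 at 1.50 min to 0.448 at 7.50 min, passing through an even split between those times.

    2 X → Z (k = 1800 L mol⁻¹ s⁻¹)
    Q + D ⇌ X (K = 900 L mol⁻¹, k = 29000 L mol⁻¹ s⁻¹)
    X ⇌ D + L (K = 0.0520 M, k = 25.0 s⁻¹)
    L ⇌ E (K = 1.80, k = 0.00620 s⁻¹)

With 64% of Q left in the flask, the share gives L as 14.9%, against the 14.1% found. The neighbouring flask charges 28 mM of Q at the same loading and time, and 52% of its Q is left at 15 min. The same share then gives 19.9%, and that flask holds 18.9% of L, which stands 4.8 points above the asked flask.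

All runs were generated by integration on assumed constants, noise included.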